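**Retrosynthetic overview**

1. Testudinariol A is C2-symmetric: the central CH2–CH2 bond is made last by tail-to-tail reductive homocoupling of two identical C15 allylic bromides 25.
2. Each oxane is opened at O-1–C-6: the C-2 oxygen displaces a C-6 mesylate with inversion, and only the CH2O group geminal to the chain can reach C-6.
3. The open chain comes from one three-component union of cyclopentanecarbaldehyde 15, ethylene (from EtMgBr on Cp2ZrCl2) and the symmetric butyne 17, which forms C-3–C-4 and C-5–C-6 together.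
4. Enabling feature: in each oxane, C-4/C-5 is an unsubstituted CH2–CH2 between the sp2 carbon C-3 and the carbinol carbon C-6, the exocyclic alkene H is cis to C-4, and ring C-2 and the linker CH2 are cis CH2 groups on the alkene, i.e. a latent but-2-yne-1,4-diol.
5. Ring order: cyclopentane first (nickel-catalysed allenyl-aldehyde cyclization, step 7, stereocentre from an oxazolidinone auxiliary), oxane second (step 13), union of the halves last (step 15).

Key step: step 11

Remark: oxane atoms are numbered O-1, C-2 (OCH2), C-3 (alkylidene carbon), C-4, C-5, C-6 (carbon bearing the cyclopentyl group); η5-C5H5 ligands are drawn as σ-bonded C5H5 rings in SMILES; CIP descriptors of the cyclopentane carbons change with the oxygen substituents although the spatial arrangement stays the same.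

**Route**

Step 1
Reactants: 1 hex-5-ynoic acid; 2 (S)-4-benzyl-1,3-oxazolidin-2-one
Product: 4 (S)-4-benzyl-3-(hex-5-ynoyl)-1,3-oxazolidin-2-one, via hex-5-ynoic pivalic anhydride 3 (not isolated)
Conditions: PivCl, Et3N, THF, −20 °C; then LiCl, 2, −20 °C → rt
Reagents that add atoms: none
Why: N-acylation of the oxazolidinone auxiliary through the mixed pivalic anhydride (LiCl/Et3N acyl transfer) is a standard coupling and creates no stereocentre.

Step 2
Reactants: 4 (S)-4-benzyl-3-(hex-5-ynoyl)-1,3-oxazolidin-2-one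
Product: 6 (S)-4-benzyl-3-[(2R)-2-(hydroxymethyl)hex-5-ynoyl]-1,3-oxazolidin-2-one, via titanium enolate 5 (not isolated)
Conditions: TiCl4, i-Pr2NEt, CH2Cl2, 0 °C; then 1,3,5-trioxane, TiCl4, 0 °C
Reagents that add atoms: 1,3,5-trioxane (formaldehyde source) C1OCOCO1
Why: auxiliary-controlled aldol-type hydroxymethylation (Evans titanium-enolate chemistry) in which TiCl4-activated formaldehyde attacks the chelated (Z)-enolate 5 on the face opposite the benzyl group, setting the 2R centre that becomes the cyclopentane carbon carrying the oxane.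

Step 3
Reactants: 6 (S)-4-benzyl-3-[(2R)-2-(hydroxymethyl)hex-5-ynoyl]-1,3-oxazolidin-2-one
Product: 7 (S)-4-benzyl-3-[(2R)-2-{[(triethylsilyl)oxy]methyl}hex-5-ynoyl]-1,3-oxazolidin-2-one
Conditions: TESCl, imidazole, CH2Cl2, 0 °C
Reagents that add atoms: chlorotriethylsilane CC[Si](Cl)(CC)CC
Why: silylation of the primary alcohol, with TES chosen because it survives steps 4–8 and can later be oxidized directly to the aldehyde.

Step 4
Reactants: 7 (S)-4-benzyl-3-[(2R)-2-{[(triethylsilyl)oxy]methyl}hex-5-ynoyl]-1,3-oxazolidin-2-one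
Product: 8 (2S)-2-{[(triethylsilyl)oxy]methyl}hex-5-yn-1-ol
Conditions: LiBH4, MeOH (1 equiv), Et2O, 0 °C
Reagents that add atoms: none
Why: reductive cleavage of the N-acyl oxazolidinone with LiBH4 gives the primary alcohol and returns the auxiliary without touching the stereocentre (the descriptor changes only through priorities).

Step 5
Reactants: 8 (2S)-2-{[(triethylsilyl)oxy]methyl}hex-5-yn-1-ol
Product: 10 (2S)-2-{[(triethylsilyl)oxy]methyl}hepta-5,6-dien-1-ol, via propargylic amine 9 (not isolated)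
Conditions: (CH2O)n, CuI (0.5 equiv), Cy2NH, 1,4-dioxane, reflux
Reagents that add atoms: paraformaldehyde (as formaldehyde) C=O
Why: Crabbé allene homologation, in which a copper-mediated Mannich reaction gives propargylic amine 9 that loses the imine by a 1,5-hydride shift to give the terminal allene, leaving the remote stereocentre untouched.

Step 6
Reactants: 10 (2S)-2-{[(triethylsilyl)oxy]methyl}hepta-5,6-dien-1-ol
Product: 11 (2R)-2-{[(triethylsilyl)oxy]methyl}hepta-5,6-dienal
Conditions: Dess–Martin periodinane, NaHCO3, CH2Cl2, 0 °C → rt; used crude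
Reagents that add atoms: none
Why: Dess–Martin oxidation under buffered, non-basic conditions should give the α-branched aldehyde without epimerization or β-elimination.

Step 7
Reactants: 11 (2R)-2-{[(triethylsilyl)oxy]methyl}hepta-5,6-dienal
Product: 12 (1S,2R,5R)-2-(prop-1-en-2-yl)-5-{[(triethylsilyl)oxy]methyl}cyclopentan-1-ol
Conditions: Ni(COD)2 (10 mol %), Me2Zn, THF, 0 °C; aq. NH4Cl
Reagents that add atoms: dimethylzinc C[Zn]C
Why: nickel-catalysed alkylative cyclization of an allenyl aldehyde, in which zerovalent nickel couples the aldehyde carbon with the proximal allene carbon and the alkenylnickel takes a methyl group from zinc, should form the cyclopentane with hydroxyl and isopropenyl cis (cis-fused metallacycle) and both trans to the pseudo-equatorial CH2OTES branch.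

Step 8
Reactants: 12 (1S,2R,5R)-2-(prop-1-en-2-yl)-5-{[(triethylsilyl)oxy]methyl}cyclopentan-1-ol
Product: 13 tert-butyldimethyl{[(1S,2R,5R)-2-(prop-1-en-2-yl)-5-{[(triethylsilyl)oxy]methyl}cyclopentyl]oxy}silane
Conditions: TBSOTf, 2,6-lutidine, CH2Cl2, −78 → 0 °C
Reagents that add atoms: tert-butyldimethylsilyl trifluoromethanesulfonate CC(C)(C)[Si](C)(C)OS(=O)(=O)C(F)(F)F
Why: silylation of the hindered secondary alcohol with the silyl triflate installs the non-chelating TBS ether that the facial selectivity of step 11 relies on.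

Step 9
Reactants: 13 tert-butyldimethyl{[(1S,2R,5R)-2-(prop-1-en-2-yl)-5-{[(triethylsilyl)oxy]methyl}cyclopentyl]oxy}silane
Product: 15 (1S,2S,3R)-2-[(tert-butyldimethylsilyl)oxy]-3-(prop-1-en-2-yl)cyclopentane-1-carbaldehyde, via alkoxysulfonium salt 14 (not isolated)
Conditions: (COCl)2, DMSO, CH2Cl2, −78 → −40 °C; then Et3N, −78 → 0 °C
Reagents that add atoms: none
Why: Swern oxidation applied directly to the primary TES ether (activated DMSO cleaves the less hindered silyl ether to alkoxysulfonium salt 14, which collapses to the aldehyde) should leave the secondary TBS ether intact, and the α-centre is already in its more stable trans arrangement.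

Step 10
Reactants: 16 but-2-yne-1,4-diol
Product: 17 1,4-bis[(triisopropylsilyl)oxy]but-2-yne
Conditions: TIPSCl, imidazole, DMF, rt
Reagents that add atoms: chlorotriisopropylsilane CC(C)[Si](Cl)(C(C)C)C(C)C
Why: standard silylation of both primary hydroxyls, with bulky TIPS groups chosen to suppress oxygen–zirconium coordination in step 11.

Step 11
Reactants: 17 1,4-bis[(triisopropylsilyl)oxy]but-2-yne; 15 (1S,2S,3R)-2-[(tert-butyldimethylsilyl)oxy]-3-(prop-1-en-2-yl)cyclopentane-1-carbaldehyde
Product: 20 (1S,4Z)-1-[(1R,2S,3R)-2-[(tert-butyldimethylsilyl)oxy]-3-(prop-1-en-2-yl)cyclopentyl]-6-[(triisopropylsilyl)oxy]-4-{[(triisopropylsilyl)oxy]methyl}hex-4-en-1-ol, via zirconacyclopentene 18 (not isolated), via oxazirconacycloheptene 19 (not isolated)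
Conditions: Cp2ZrCl2 (1.3 equiv), EtMgBr (2.6 equiv), THF, −78 °C; 17 (1.4 equiv), −78 → 0 °C; 15 (1.0 equiv), 0 °C → rt; 1 M HCl, 0 °C
Reagents that add atoms: ethylmagnesium bromide CC[Mg]Br
Why: Cp2ZrEt2 formed from Cp2ZrCl2 and EtMgBr loses ethane to give the zirconocene–ethylene complex, alkyne 17 inserts to give zirconacyclopentene 18 (C-3–C-4 bond, Zr and C-4 cis), aldehyde 15 then inserts into the more reactive Zr–C(sp3) bond to give oxazirconacycloheptene 19 (C-5–C-6 bond), and acid cleaves the Zr–O and Zr–C(sp2) bonds with retention. The closest known reaction type is the zirconocene-mediated three-component coupling of an internal alkyne, ethylene (from EtMgBr) and an aldehyde through a zirconacyclopentene. No ring of the target is closed here; the two temporary zirconacycles arise by alkyne insertion into the zirconacyclopropane (five-membered) and by carbonyl insertion (expansion to seven-membered) and are opened again in the quench. The new carbinol centre C-6 is controlled by the adjacent cyclopentane stereocentre: Felkin–Anh addition anti to the ring bond leading to the silyloxy-bearing carbon, reinforced by the 1,3-anti preference of a non-chelating β-silyloxy aldehyde, should give the 6S alcohol, which is the configuration the invertive ring closure of step 13 needs. The Z-alkene follows from syn carbometalation and retentive protonolysis, and no regiochemical question arises because 17 is symmetric. The selectivities needed are insertion at Zr–C(sp3) in preference to ethylene extrusion and survival of the propargylic C–O bonds, which the low temperature and the bulky, poorly coordinating TIPS ethers are meant to secure.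

Step 12
Reactants: 20 (1S,4Z)-1-[(1R,2S,3R)-2-[(tert-butyldimethylsilyl)oxy]-3-(prop-1-en-2-yl)cyclopentyl]-6-[(triisopropylsilyl)oxy]-4-{[(triisopropylsilyl)oxy]methyl}hex-4-en-1-ol
Product: 21 (1S,4Z)-1-[(1S,2S,3R)-2-[(tert-butyldimethylsilyl)oxy]-3-(prop-1-en-2-yl)cyclopentyl]-6-[(triisopropylsilyl)oxy]-4-{[(triisopropylsilyl)oxy]methyl}hex-4-en-1-yl methanesulfonate
Conditions: MsCl, Et3N, CH2Cl2, 0 °C
Reagents that add atoms: methanesulfonyl chloride CS(=O)(=O)Cl
Why: mesylation of the only free hydroxyl (sulfene mechanism, retention at carbon) turns the 6S carbinol into a leaving group.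

Step 13
Reactants: 21 (1S,4Z)-1-[(1S,2S,3R)-2-[(tert-butyldimethylsilyl)oxy]-3-(prop-1-en-2-yl)cyclopentyl]-6-[(triisopropylsilyl)oxy]-4-{[(triisopropylsilyl)oxy]methyl}hex-4-en-1-yl methanesulfonate
Product: 24 (1S,2S,5R)-2-[(2R,5Z)-5-(2-hydroxyethylidene)oxan-2-yl]-5-(prop-1-en-2-yl)cyclopentan-1-ol, via diol mesylate 22 (not isolated), via silyl-protected oxane 23 (not isolated)
Conditions: TBAF (6 equiv), THF, 0 °C → 50 °C
Reagents that add atoms: none
Why: fluoride cleaves the two primary TIPS ethers, and of the two cis CH2O groups only the one on C-3 can reach C-6 (the other would need a trans-cycloheptene), so it closes the oxane by a 6-exo-tet intramolecular Williamson SN2 reaction with inversion (6S to 6R) before warming removes the hindered TBS ether.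

Step 14
Reactants: 24 (1S,2S,5R)-2-[(2R,5Z)-5-(2-hydroxyethylidene)oxan-2-yl]-5-(prop-1-en-2-yl)cyclopentan-1-ol
Product: 25 (1S,2S,5R)-2-[(2R,5Z)-5-(2-bromoethylidene)oxan-2-yl]-5-(prop-1-en-2-yl)cyclopentan-1-ol
Conditions: CBr4 (1.1 equiv), PPh3 (1.1 equiv), CH2Cl2, 0 °C; used at once
Reagents that add atoms: carbon tetrabromide BrC(Br)(Br)Br
Why: the Appel reaction should convert the primary allylic alcohol into the bromide under neutral conditions without allylic transposition, while the hindered secondary cyclopentanol reacts much more slowly.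

Step 15
Reactants: 25 (1S,2S,5R)-2-[(2R,5Z)-5-(2-bromoethylidene)oxan-2-yl]-5-(prop-1-en-2-yl)cyclopentan-1-ol (two molecules)
Product: 26 testudinariol A
Conditions: CoCl(PPh3)3 (1.2 equiv per bromide), degassed benzene, rt, argon
Reagents that add atoms: none
Why: Wurtz-type reductive homocoupling of allylic bromides by the monovalent cobalt complex should join the two primary termini head-to-head, because the other allyl terminus is fully substituted, with retention of the trisubstituted alkene geometry and without forming a stereocentre.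

**Compound list**

1 | hex-5-ynoic acid | C#CCCCC(=O)O | starting material
2 | (S)-4-benzyl-1,3-oxazolidin-2-one | O=C1N[C@@H](Cc2ccccc2)CO1 | starting material
3 | hex-5-ynoic pivalic anhydride (in situ) | C#CCCCC(=O)OC(=O)C(C)(C)C | intermediate
4 | (S)-4-benzyl-3-(hex-5-ynoyl)-1,3-oxazolidin-2-one | C#CCCCC(=O)N1[C@@H](Cc2ccccc2)COC1=O | intermediate
5 | trichlorotitanium (Z)-enolate of 4 (in situ) | C#CCC/C=C(\O[Ti](Cl)(Cl)Cl)N1[C@@H](Cc2ccccc2)COC1=O | intermediate
6 | (S)-4-benzyl-3-[(2R)-2-(hydroxymethyl)hex-5-ynoyl]-1,3-oxazolidin-2-one | C#CCC[C@H](CO)C(=O)N1[C@@H](Cc2ccccc2)COC1=O | intermediate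
7 | (S)-4-benzyl-3-[(2R)-2-{[(triethylsilyl)oxy]methyl}hex-5-ynoyl]-1,3-oxazolidin-2-one | C#CCC[C@H](CO[Si](CC)(CC)CC)C(=O)N1[C@@H](Cc2ccccc2)COC1=O | intermediate
8 | (2S)-2-{[(triethylsilyl)oxy]methyl}hex-5-yn-1-ol | C#CCC[C@H](CO[Si](CC)(CC)CC)CO | intermediate
9 | (2S)-7-(dicyclohexylamino)-2-{[(triethylsilyl)oxy]methyl}hept-5-yn-1-ol (in situ) | C(N(C1CCCCC1)C1CCCCC1)C#CCC[C@H](CO[Si](CC)(CC)CC)CO | intermediate
10 | (2S)-2-{[(triethylsilyl)oxy]methyl}hepta-5,6-dien-1-ol | C=C=CCC[C@H](CO[Si](CC)(CC)CC)CO | intermediate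
11 | (2R)-2-{[(triethylsilyl)oxy]methyl}hepta-5,6-dienal | C=C=CCC[C@H](CO[Si](CC)(CC)CC)C=O | intermediate
12 | (1S,2R,5R)-2-(prop-1-en-2-yl)-5-{[(triethylsilyl)oxy]methyl}cyclopentan-1-ol | C=C(C)[C@H]1CC[C@H](CO[Si](CC)(CC)CC)[C@H]1O | intermediate
13 | tert-butyldimethyl{[(1S,2R,5R)-2-(prop-1-en-2-yl)-5-{[(triethylsilyl)oxy]methyl}cyclopentyl]oxy}silane | C=C(C)[C@H]1CC[C@H](CO[Si](CC)(CC)CC)[C@H]1O[Si](C)(C)C(C)(C)C | intermediate
14 | {[(1R,2S,3R)-2-[(tert-butyldimethylsilyl)oxy]-3-(prop-1-en-2-yl)cyclopentyl]methoxy}dimethylsulfonium chloride (in situ) | C=C(C)[C@H]1CC[C@H](CO[S+](C)C)[C@H]1O[Si](C)(C)C(C)(C)C.[Cl-] | intermediate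
15 | (1S,2S,3R)-2-[(tert-butyldimethylsilyl)oxy]-3-(prop-1-en-2-yl)cyclopentane-1-carbaldehyde | C=C(C)[C@H]1CC[C@H](C=O)[C@H]1O[Si](C)(C)C(C)(C)C | intermediate
16 | but-2-yne-1,4-diol | OCC#CCO | starting material
17 | 1,4-bis[(triisopropylsilyl)oxy]but-2-yne | CC(C)[Si](C(C)C)(C(C)C)OCC#CCO[Si](C(C)C)(C(C)C)C(C)C | intermediate
18 | 1,1-bis(η5-cyclopentadienyl)-2,3-bis{[(triisopropylsilyl)oxy]methyl}-1-zirconacyclopent-2-ene (in situ) | C1=CC(C=C1)[Zr]2(C3C=CC=C3)CCC(CO[Si](C(C)C)(C(C)C)C(C)C)=C2CO[Si](C(C)C)(C(C)C)C(C)C | intermediate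
19 | (7S)-2,2-bis(η5-cyclopentadienyl)-7-[(1S,2S,3R)-2-[(tert-butyldimethylsilyl)oxy]-3-(prop-1-en-2-yl)cyclopentyl]-3,4-bis{[(triisopropylsilyl)oxy]methyl}-1-oxa-2-zirconacyclohept-3-ene (in situ) | C=C(C)[C@H]1CC[C@H]([C@@H]2CCC(CO[Si](C(C)C)(C(C)C)C(C)C)=C(CO[Si](C(C)C)(C(C)C)C(C)C)[Zr](C3C=CC=C3)(C3C=CC=C3)O2)[C@H]1O[Si](C)(C)C(C)(C)C | intermediate
20 | (1S,4Z)-1-[(1R,2S,3R)-2-[(tert-butyldimethylsilyl)oxy]-3-(prop-1-en-2-yl)cyclopentyl]-6-[(triisopropylsilyl)oxy]-4-{[(triisopropylsilyl)oxy]methyl}hex-4-en-1-ol | C=C(C)[C@H]1CC[C@H]([C@@H](O)CC/C(CO[Si](C(C)C)(C(C)C)C(C)C)=C/CO[Si](C(C)C)(C(C)C)C(C)C)[C@H]1O[Si](C)(C)C(C)(C)C | intermediate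
21 | (1S,4Z)-1-[(1S,2S,3R)-2-[(tert-butyldimethylsilyl)oxy]-3-(prop-1-en-2-yl)cyclopentyl]-6-[(triisopropylsilyl)oxy]-4-{[(triisopropylsilyl)oxy]methyl}hex-4-en-1-yl methanesulfonate | C=C(C)[C@H]1CC[C@H]([C@@H](OS(C)(=O)=O)CC/C(CO[Si](C(C)C)(C(C)C)C(C)C)=C/CO[Si](C(C)C)(C(C)C)C(C)C)[C@H]1O[Si](C)(C)C(C)(C)C | intermediate
22 | (1S,4Z)-1-[(1S,2S,3R)-2-[(tert-butyldimethylsilyl)oxy]-3-(prop-1-en-2-yl)cyclopentyl]-6-hydroxy-4-(hydroxymethyl)hex-4-en-1-yl methanesulfonate (in situ) | C=C(C)[C@H]1CC[C@H]([C@@H](OS(C)(=O)=O)CC/C(CO)=C/CO)[C@H]1O[Si](C)(C)C(C)(C)C | intermediate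
23 | (2Z)-2-[(6R)-6-[(1R,2S,3R)-2-[(tert-butyldimethylsilyl)oxy]-3-(prop-1-en-2-yl)cyclopentyl]oxan-3-ylidene]ethan-1-ol (in situ) | C=C(C)[C@H]1CC[C@H]([C@H]2CC/C(=C/CO)CO2)[C@H]1O[Si](C)(C)C(C)(C)C | intermediate
24 | (1S,2S,5R)-2-[(2R,5Z)-5-(2-hydroxyethylidene)oxan-2-yl]-5-(prop-1-en-2-yl)cyclopentan-1-ol | C=C(C)[C@H]1CC[C@H]([C@H]2CC/C(=C/CO)CO2)[C@H]1O | intermediate
25 | (1S,2S,5R)-2-[(2R,5Z)-5-(2-bromoethylidene)oxan-2-yl]-5-(prop-1-en-2-yl)cyclopentan-1-ol | C=C(C)[C@H]1CC[C@H]([C@H]2CC/C(=C/CBr)CO2)[C@H]1O | intermediate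
26 | testudinariol A | C=C(C)[C@H]1CC[C@H]([C@H]2CC/C(=C/CC/C=C3/CC[C@H]([C@H]4CC[C@H](C(=C)C)[C@@H]4O)OC3)CO2)[C@H]1O | target

**Step count**

Total step count: 15. Longest linear sequence: 14 steps (steps 1–9 and 11–15; step 10 is a one-step side branch).

**Steps most likely to fail, with fallbacks**

1. Step 11. A silyloxide may be eliminated from the (silyloxymethyl)alkenyl–zirconium unit of 18 or 19 (allene formation and loss of the C-2 oxygen). Ethylene may be extruded from 18, giving direct alkyne–aldehyde coupling. Facial discrimination at the aldehyde may be weak. The fallback sets out from 17 and 15, returns at 20, and makes the two bonds in separate, well-precedented operations. Palladium-catalysed syn-hydrostannation of 17 (Bu3SnH, PdCl2(PPh3)2, THF) should give the (E)-vinylstannane F1 without any regiochemical question, since 17 is symmetric. Tin–lithium exchange (MeLi, THF, −78 °C) and opening of ethylene oxide with BF3·OEt2 should give the (Z)-homoallylic alcohol F2, which forms C-3–C-4 with retention at the alkene. I2, PPh3 and imidazole should then give the primary iodide F3. Iodine–lithium exchange (t-BuLi, 2 equiv, Et2O–pentane, −78 °C) and Felkin–Anh addition of the alkyllithium to aldehyde 15 should form C-5–C-6 and give 20.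

2. Step 13. E2 elimination of the branched secondary mesylate, or attack of fluoride at C-6 or at sulfur, may compete with a slow intramolecular SN2 displacement. The fallback sets out from 20 and returns at 24, and it replaces the invertive substitution by a reductive etherification. Dess–Martin oxidation of 20 should give ketone F4. Desilylation with TBAF buffered by AcOH should free the hydroxyls, and the C-3 CH2OH, the only one that can reach the carbonyl, should close to the six-membered hemiketal F5. Ionic reduction (Et3SiH, BF3·OEt2, CH2Cl2–MeCN, −40 °C) of the derived cyclic oxocarbenium ion, with hydride delivered in the Felkin–Anh sense anti to the ring bond leading to the oxygen-bearing cyclopentane carbon, should give the 6R oxane 24.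

3. Step 15. Head-to-tail (SN2′-type) coupling, erosion of the alkene geometry through allyl-metal or allyl-radical isomerization, or simple reduction of the bromide may occur. The fallback sets out from 25 and returns at 26, and it replaces the reductive coupling by a polar sulfone alkylation–desulfonylation (Biellmann-type). Displacement of bromide in 25 by PhSO2Na (DMF, rt) should give the allylic sulfone F6. Double deprotonation (n-BuLi, 2.1 equiv, THF–DMPU, −78 °C) and C-alkylation of the sulfonyl carbanion with a second molecule of 25 should give the coupled sulfone F7. Palladium-catalysed reductive desulfonylation (LiBHEt3, PdCl2(dppp) cat., THF, 0 °C), with hydride delivered to the less substituted allyl terminus, should give 26.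

**Further compounds**

F1 | step 11 | (E)-tributyl{1,4-bis[(triisopropylsilyl)oxy]but-2-en-2-yl}stannane | CCCC[Sn](CCCC)(CCCC)/C(CO[Si](C(C)C)(C(C)C)C(C)C)=C/CO[Si](C(C)C)(C(C)C)C(C)C
F2 | step 11 | (3Z)-5-[(triisopropylsilyl)oxy]-3-{[(triisopropylsilyl)oxy]methyl}pent-3-en-1-ol | OCC/C(CO[Si](C(C)C)(C(C)C)C(C)C)=C/CO[Si](C(C)C)(C(C)C)C(C)C
F3 | step 11 | (2Z)-2-(2-iodoethyl)-1,4-bis[(triisopropylsilyl)oxy]but-2-ene | ICC/C(CO[Si](C(C)C)(C(C)C)C(C)C)=C/CO[Si](C(C)C)(C(C)C)C(C)C
F4 | step 13 | (4Z)-1-[(1S,2S,3R)-2-[(tert-butyldimethylsilyl)oxy]-3-(prop-1-en-2-yl)cyclopentyl]-6-[(triisopropylsilyl)oxy]-4-{[(triisopropylsilyl)oxy]methyl}hex-4-en-1-one | C=C(C)[C@H]1CC[C@H](C(=O)CC/C(CO[Si](C(C)C)(C(C)C)C(C)C)=C/CO[Si](C(C)C)(C(C)C)C(C)C)[C@H]1O[Si](C)(C)C(C)(C)C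
F5 | step 13 | (1S,2S,5R)-2-[(5Z)-2-hydroxy-5-(2-hydroxyethylidene)oxan-2-yl]-5-(prop-1-en-2-yl)cyclopentan-1-ol (hemiketal, anomer mixture) | C=C(C)[C@H]1CC[C@H](C2(O)CC/C(=C/CO)CO2)[C@H]1O
F6 | step 15 | (1S,2S,5R)-2-[(2R,5Z)-5-[2-(benzenesulfonyl)ethylidene]oxan-2-yl]-5-(prop-1-en-2-yl)cyclopentan-1-ol | C=C(C)[C@H]1CC[C@H]([C@H]2CC/C(=C/CS(=O)(=O)c3ccccc3)CO2)[C@H]1O
F7 | step 15 | testudinariol A carrying a benzenesulfonyl group on one carbon of the central CH2–CH2 unit (epimer mixture at that carbon) | C=C(C)[C@H]1CC[C@H]([C@H]2CC/C(=C/C(S(=O)(=O)c3ccccc3)C/C=C3/CC[C@H]([C@H]4CC[C@H](C(=C)C)[C@@H]4O)OC3)CO2)[C@H]1O
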